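Assumption: (2Z)-3-methylpent-2-en-4-yn-1-ol, ethyl glyoxylate, methyl 3-hydroxypropanoate and (2R)-2-methylbutanoic acid are taken as purchased, and germacrane numbering is used throughout (C1–C10 ring, C11–C13 lactone carbons, C14 on C10, C15 on C4).

## The problem

The target is a germacranolide: a ten-membered carbocycle fused across C6–C7 to a butenolide whose tetrasubstituted C7=C11 bond carries the acetoxymethyl carbon C13. A trans 1,10-oxirane and a cis 4,5-oxirane flank the Z C2=C3 bond, C6 bears the lactone oxygen and C8 the (2R)-2-methylbutanoate. Six ring stereocentres (1R,4R,5S,6S,8S,10S) and one in the acyl group therefore have to be set. They fall into three groups. C4/C5 can be fixed by a reagent on an acyclic allylic alcohol and can then direct C6 by 1,2-induction; C8 is insulated from both neighbours and needs its own catalyst control; C10 can again be fixed by a reagent and can direct C1. Little rough treatment is tolerated: both oxiranes are allylic, C6–H is the γ-hydrogen of the butenolide with an oxirane oxygen β to it, the C13 acetate is a vinylogous leaving group, and the C14 hydroxyl sits four atoms from the C8 ester. Ring closure is the second difficulty, because a ten-membered ring with a cis alkene and a fused five-membered ring is strained and must be closed without disturbing this functionality. The feature that opens the structure is C1: it is an oxygenated carbon between the Z alkene and the quaternary C10, and its oxygen, C10 and the C14 hydroxyl together are a 2,3-epoxy alcohol in its rearranged form. Read backwards through an epoxide migration, C1 becomes a secondary allylic alcohol beside a C10–C14 spiro-oxirane, which is the adduct of a Z-alkenyl metal at C2 with a non-enolisable glycidic aldehyde.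

## Retrosynthesis

**25 to 24.** The O–C10 bond of the 1,10-oxirane is cut and the oxygen is returned to C14, which gives the spiro-oxirane alcohol 24; forward this is a Payne rearrangement. The neighbouring options are epoxidation of a ring-trans C1=C10 alkene beside C2=C3, or closure from a C1 leaving group by a tertiary alkoxide. They would need face control on a flexible medium ring or a displacement next to a vinyl oxirane. 24 has the same atoms, but its C10 centre can be set by an acyclic Sharpless epoxidation and its C1 carbinol is a retron for carbonyl addition. The forward step must let the C1 alkoxide open the spiro-oxirane at C10 with inversion in the presence of two esters, the butenolide and the second oxirane.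

**24 to 23.** The ring is opened at C1–C2, giving the iodo aldehyde 23. The other ring bonds are worse places to cut: metathesis at C2=C3 would have to give a Z alkene between two oxiranes in a ten-membered ring, and C8–C9 or C9–C10 offer no activating group. The C1–C2 cut removes the ring and one stereocentre. The aldehyde that results has no α-hydrogen, and the alkenyl iodide is the mildest nucleophile precursor. The forward reaction must keep the Z geometry, touch neither the esters nor the oxiranes, and choose one face of the aldehyde.

**23 to 19.** Three functional-group changes lead back through 22, 21 and 20 to the allylic alcohol 19. The aldehyde comes from the primary alcohol 22, the Z-iodoalkene from the terminal alkyne of 20 by way of the iodoalkyne 21, and the spiro-oxirane from the 2-substituted allylic alcohol 19 by Sharpless epoxidation. The alkyne is carried as long as possible because an alkenyl iodide would not survive the earlier chromium step. The epoxidation precedes the alkyne reduction so that no 1,1-disubstituted alkene is present when diimide is used.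

**19 to 14.** The two acyl groups and the free C1 hydroxyl are traced to three differentiated ethers in 14. The p-methoxybenzyl ether of 18 is removed last. The C8 ester is made from 16 and acid 17, the C13 acetate from diol 15, and 15 from the bis-silyl ether 14. Acetylating the primary hydroxyl before the secondary one avoids a separate protecting step, and the acetate has no incentive to move to the secondary oxygen.

**14 to 9 and 12.** The butenolide is cut at C6–C7 and at the lactone C–O bond, giving enol triflate 9 and epoxy aldehyde 12, with hydroxy ester 13 as the link. Cutting C5–C6 instead would require building the oxirane after the coupling, next to the acidic C6–H. Cutting C7–C8 would leave C8 uncontrolled. The chosen cut lets the C4/C5 oxirane, already in place, direct C6. It asks for an alkenyl metal that tolerates an ester, a silyl ether next to the metal-bearing carbon and an alkynyl oxirane in the partner.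

**12 to 10.** The aldehyde 12 comes from epoxy alcohol 11, and 11 from the Z-enynol 10 by Sharpless epoxidation. The cis relation of C3 and C6 across the oxirane is the Z geometry of 10, and both centres are set by the reagent.

**9 to 5 and 7.** The triflate 9 is the enol derivative of β-keto ester 8. Cutting C7–C11 of 8 gives the α-silyloxy ester 5 and the propanoate 7 (from 6), to be joined by a crossed Claisen condensation. The ring would otherwise require a stereodefined tetrasubstituted acyclic alkene; here its geometry is reduced to that of a chelated enolate.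

**5 to 1 and 3.** The C8–C9 bond of 4, the parent alcohol of 5, is cut into ethyl glyoxylate 3 and the methallyl ether 2, made from 1. A carbonyl-ene reaction forms this bond, creates C8 under catalyst control and leaves the C10=C14 methylene and the C1 oxygen in place in one step.

## Roads not taken

**Alternative 1:** The ring would be reached by contraction. C6 and C13 are first joined through an ether oxygen in a thirteen-membered ring; lithiation at C6 then triggers a [2,3]-Wittig shift that forms C6–C7, breaks O–C13 and gives the ten-membered trienol A1. The merits are real. A thirteen-membered ether is far easier to close than a ten-membered carbocycle, ring contraction of this kind is a proven entry to germacrane rings, and the ordered transition state sets the C6/C7 relation. In ring formation this road is better than the chosen one, which needs high dilution and a large excess of a chromium salt. Its weak points lie after the key step.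
- A1 has C7 as an sp3 centre, C11=C13 as an exocyclic methylene and C12 at the alcohol level. The 7(11)-ene with a C13 acetate therefore needs an oxidation to the lactone and an allylic transposition.
- The conjugated C10=C1–C2=C3–C4=C5 triene must be converted into two oxiranes while the middle alkene is spared.
- As drawn, A1 has a ring-cis C1=C10 bond and C3 and C6 trans across C4=C5. The target has a trans 1,10-oxirane and a cis 4,5-oxirane, so direct oxygen transfer would give the wrong relative configuration at both ends.
- The alkyllithium step excludes esters, so all acyl groups and their protecting-group changes come afterwards.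

The chosen plan sets against the easier ring closure that its closure product already holds every carbon at the final oxidation level and both oxirane configurations from reagent-controlled acyclic epoxidations.

**Alternative 2:** C1–C10 and C1–O would be cut together. Forward, an allylic sulfonium salt at C1 is deprotonated by a potassium amide base, the ylide adds to a C10 ketone, and the betaine closes to the oxirane with loss of the sulfide. The ten-membered ring and the 1,10-oxirane form in one step to give A2. This is more direct than the chosen pair of ring closure and rearrangement, and it never exposes a free C14 alkoxide near the C8 ester; in that respect it is the better road. Against it stand four points.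
- C1 and C10 are created together with no adjacent control element, so both the trans geometry and the absolute sense of the oxirane depend on a macrocyclic betaine.
- The C10 ketone has enolisable methylenes on both sides, and the amide base also threatens C6–H of the butenolide and the acetate.
- The allylic ylide is ambident (C1 or C3), and the sulfonium group must be installed beside a vinyl oxirane.
- A2 still needs two desilylations and an acylation.

The chosen plan sets against it a C10 centre fixed beforehand by a reagent, 1,2-induction at C1, an electrophile that cannot enolise, and a nucleophile generated under neutral conditions.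

**Alternative 3:** The ring would come from ring expansion. The potassium alkoxide of a cis-1,2-dialkenylcyclohexenol undergoes an anionic oxy-Cope shift that forms C8–C9 and gives the ten-membered dienone A3, with a C6 ketone and the C8 centre set by chirality transfer. The pericyclic step avoids the entropy of macrocyclisation, is strongly accelerated and scales well; for forming the ring it is better than a chromium-mediated closure. For this target the distance from A3 is the problem.
- None of C11–C13 is present. A butenolide would have to be annulated onto the C6 ketone and C7, with the direction of enolisation (C5 or C7) to be controlled.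
- The ring-cis C1=C10 bond again maps onto a cis oxirane, not the trans one of the target.
- The protected 4,5-diol must be turned into the cis oxirane by activation and displacement.
- The C8 ether must be exchanged for the ester.

This is many steps after the key step, against one in the chosen plan, which answers the better ring formation of this road with a closure that also sets C1 and relays it to C10.

Key step: step 18

## Route

Step 1
Reactants: 1 2-methylprop-2-en-1-ol
Product: 2 methallyl 4-methoxybenzyl ether
Conditions: NaH, 4-methoxybenzyl chloride, Bu4NI (cat.), THF/DMF, 0 °C to rt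
Reagents that add atoms: 4-methoxybenzyl chloride, COc1ccc(CCl)cc1
Why: Williamson ether synthesis of a primary allylic alkoxide with a benzylic chloride; the ether is later removed oxidatively at neutral pH.

Step 2
Reactants: 2 methallyl 4-methoxybenzyl ether; 3 ethyl glyoxylate
Product: 4 ethyl (2S)-2-hydroxy-4-{[(4-methoxybenzyl)oxy]methyl}pent-4-enoate
Conditions: (S)-BINOL (10 mol%), TiCl2(OiPr)2 (10 mol%), 4 Å molecular sieves, CH2Cl2, −30 °C
Reagents that add atoms: none
Why: Catalytic asymmetric carbonyl-ene reaction of a glyoxylate with a 1,1-disubstituted alkene: C8–C9 forms at the terminal methylene while a methyl hydrogen is transferred, the hydrogens next to the ether oxygen being inductively deactivated. By analogy with simple 1,1-disubstituted alkenes, where the (R)-ligand gives (R)-hydroxy esters, the (S)-BINOL–titanium Lewis acid should shield one face of the chelated glyoxylate and set (8S).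

Step 3
Reactants: 4 (S)-hydroxy ester
Product: 5 ethyl (2S)-4-{[(4-methoxybenzyl)oxy]methyl}-2-[(triethylsilyl)oxy]pent-4-enoate
Conditions: Et3SiCl, imidazole, CH2Cl2, 0 °C
Reagents that add atoms: chlorotriethylsilane, CC[Si](Cl)(CC)CC
Why: Standard silylation of a secondary alcohol; the triethylsilyl group is chosen to fall together with the primary silyl ether in step 10.

Step 4
Reactants: 6 methyl 3-hydroxypropanoate
Product: 7 methyl 3-{[tert-butyl(dimethyl)silyl]oxy}propanoate
Conditions: t-BuMe2SiCl, imidazole, CH2Cl2, rt
Reagents that add atoms: tert-butylchlorodimethylsilane, CC(C)(C)[Si](C)(C)Cl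
Why: Standard silylation of a primary alcohol.

Step 5
Reactants: 5 α-silyloxy ester; 7 silyloxypropanoate
Product: 8 β-keto ester (C11 epimers)
Conditions: LiN(iPr)2, 7 (2.5 equiv), THF, −78 °C; then 5, −78 to −50 °C; aq. NH4Cl
Reagents that add atoms: none
Why: Crossed Claisen condensation: the lithium enolate of 7, used in excess at a temperature where loss of silyloxide is slow, acylates the inductively activated ester 5, and the product is stored as its stabilised enolate until the quench. C8 is not epimerised because deprotonation takes place between the two carbonyl groups.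

Step 6
Reactants: 8 β-keto ester
Product: 9 (Z)-enol triflate
Conditions: NaH, Et2O, 0 °C; then (CF3SO2)2O, −78 to 0 °C
Reagents that add atoms: trifluoromethanesulfonic anhydride, O=S(=O)(OS(=O)(=O)C(F)(F)F)C(F)(F)F
Why: O-Sulfonylation of the sodium enolate of a β-keto ester; the sodium chelate between enolate oxygen and ester carbonyl holds these groups cis, so the triflate should form as the Z isomer, the geometry needed for lactonisation in step 9.

Step 7
Reactants: 10 (2Z)-3-methylpent-2-en-4-yn-1-ol
Product: 11 [(2S,3R)-3-ethynyl-3-methyloxiran-2-yl]methanol
Conditions: Ti(OiPr)4 (10 mol%), L-(+)-diethyl tartrate (12 mol%), t-BuOOH, 4 Å molecular sieves, CH2Cl2, −20 °C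
Reagents that add atoms: tert-butyl hydroperoxide, CC(C)(C)OO
Why: Sharpless asymmetric epoxidation of a 3,3-disubstituted Z-allylic alcohol (a nerol-type substrate); with the L-(+)-tartrate the oxygen is delivered to the face that gives C4 (R) and C5 (S), and the cis relation of C3 and C6 follows from the Z alkene.

Step 8
Reactants: 11 epoxy alcohol
Product: 12 (2R,3R)-3-ethynyl-3-methyloxirane-2-carbaldehyde
Conditions: Dess–Martin periodinane, pyridine, CH2Cl2, 0 °C; used as a solution
Reagents that add atoms: none
Why: Dess–Martin oxidation of a primary epoxy alcohol under buffered conditions that do not epimerise the α-centre; the volatile aldehyde is not stored.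

Step 9
Reactants: 9 (Z)-enol triflate; 12 epoxy aldehyde
Product: 14 bis-silyl butenolide, via hydroxy ester 13 (not isolated)
Conditions: CrCl2 (4 equiv), NiCl2 (2 mol%), DMF, rt; aqueous work-up
Reagents that add atoms: none
Why: Nozaki–Hiyama–Kishi coupling of an alkenyl triflate: zerovalent nickel inserts into the C7–O bond, the alkenyl group passes with retention to trivalent chromium and adds to the aldehyde only, and the alkoxide of 13 closes onto the cis methyl ester (5-exo-trig) to give the butenolide. C6 is set by 1,2-induction from C5 in the polar Felkin–Anh sense (C5–O anti to the nucleophile, H5 beside the aldehyde hydrogen), which should favour (6S); the minor enantiomers of both fragments end up as separable diastereomers.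

Step 10
Reactants: 14 bis-silyl butenolide
Product: 15 butenolide diol
Conditions: Bu4NF, AcOH (1:1), THF, 0 °C to rt
Reagents that add atoms: none
Why: Fluoride cleavage of the secondary triethylsilyl and the primary tert-butyldimethylsilyl ether; buffering with acetic acid keeps the medium near neutral, so neither C6–H is removed nor the 4,5-oxirane activated towards the free C8 hydroxyl.

Step 11
Reactants: 15 butenolide diol
Product: 16 C13 acetate with free C8 hydroxyl
Conditions: AcCl (1.05 equiv), 2,4,6-collidine, CH2Cl2, −78 °C
Reagents that add atoms: acetyl chloride, CC(Cl)=O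
Why: Kinetic acylation of the primary allylic hydroxyl in the presence of the hindered secondary one; migration of the acetate to the secondary oxygen would be uphill.

Step 12
Reactants: 16 hydroxy acetate; 17 (2R)-2-methylbutanoic acid
Product: 18 C8 (2R)-2-methylbutanoate
Conditions: N,N'-dicyclohexylcarbodiimide, DMAP (cat.), CH2Cl2, 0 °C to rt
Reagents that add atoms: none
Why: Steglich esterification (carbodiimide activation, acyl transfer through the acylpyridinium ion); the acid carries only alkyl groups at its stereocentre, so epimerisation through a ketene is not expected.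

Step 13
Reactants: 18 diester p-methoxybenzyl ether
Product: 19 allylic alcohol
Conditions: DDQ, CH2Cl2/pH 7 phosphate buffer, 0 °C
Reagents that add atoms: none
Why: Oxidative cleavage of the p-methoxybenzyl ether through its benzylic cation and hemiacetal at neutral pH; esters, oxirane, alkyne and butenolide are not oxidised.

Step 14
Reactants: 19 allylic alcohol
Product: 20 spiro-epoxy alcohol
Conditions: Ti(OiPr)4 (20 mol%), L-(+)-diethyl tartrate (24 mol%), t-BuOOH, 4 Å molecular sieves, CH2Cl2, −20 °C
Reagents that add atoms: tert-butyl hydroperoxide, CC(C)(C)OO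
Why: Sharpless asymmetric epoxidation of a 2-substituted allylic alcohol; the electron-poor butenolide alkene is inert, and the L-(+)-tartrate reagent should deliver oxygen to the face that gives the (10S)-epoxy alcohol (the 2-methylglycidol series), reagent control overriding the remote centres.

Step 15
Reactants: 20 spiro-epoxy alcohol
Product: 21 iodoalkyne
Conditions: N-iodosuccinimide, AgNO3 (10 mol%), acetone, rt, dark
Reagents that add atoms: N-iodosuccinimide, O=C1CCC(=O)N1I
Why: Silver-catalysed electrophilic iodination of the terminal alkyne through the silver acetylide, under neutral conditions that leave the epoxy alcohol untouched.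

Step 16
Reactants: 21 iodoalkyne
Product: 22 (Z)-iodoalkene
Conditions: 2-nitrobenzenesulfonylhydrazide, Et3N, THF/i-PrOH, rt
Reagents that add atoms: none
Why: Diimide reduction of a 1-iodoalkyne: syn delivery of two hydrogens gives the Z-iodoalkene. The only other alkene is tetrasubstituted and electron-poor, and the C10=C14 methylene has already been epoxidised.

Step 17
Reactants: 22 (Z)-iodoalkene alcohol
Product: 23 iodo aldehyde
Conditions: Dess–Martin periodinane, pyridine, CH2Cl2, 0 °C
Reagents that add atoms: none
Why: Dess–Martin oxidation of the primary alcohol; the aldehyde is α-quaternary, cannot epimerise and is used at once.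

Step 18
Reactants: 23 iodo aldehyde
Product: 24 ten-membered C1 alcohol with C10–C14 spiro-oxirane
Conditions: CrCl2 (15 equiv), NiCl2 (0.1 equiv), DMSO/THF, 0.003 M, slow addition, rt
Reagents that add atoms: none
Why: Divalent chromium reduces the nickel salt to zerovalent nickel, which inserts into the C2–I bond with retention of the Z geometry; the alkenyl group is handed to trivalent chromium and the Z-alkenylchromium adds 1,2 to the C1 aldehyde, forming C1–C2. The closest known reaction type is the Nozaki–Hiyama–Kishi macrocyclisation of alkenyl iodides onto aldehydes, which has closed nine- to twelve-membered carbocycles. The ten-membered ring closes in a 10-exo-trig mode by this carbonyl addition; the butenolide, the cis 4,5-oxirane and the Z alkene remove rotors and turn the chain ends towards each other, and high dilution with slow addition suppresses dimers. The only new stereocentre is C1, and its control element is the adjacent quaternary C10: in the polar Felkin–Anh arrangement the C10–O bond is anti to the incoming alkenylchromium, the tied-back C14 methylene lies beside the aldehyde hydrogen and the C9 tether lies on the carbonyl-oxygen side. This rotamer has a gauche C2–C1–C10–C9 torsion that suits a ten-membered ring and leads to the (1R) alcohol. The step needs chemoselectivity for the C–I bond and the aldehyde over two esters, the allylic acetate, the butenolide and two oxiranes, which the low basicity and aldehyde selectivity of organochromium reagents provide. It also needs a configurationally stable aldehyde, which the missing α-hydrogen at C10 secures, and the oxirane oxygen on C4 is γ to the metal and cannot be eliminated.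

Step 19
Reactants: 24 ten-membered C1 alcohol
Product: 25 target
Conditions: NaH (0.3 equiv), THF, −20 to 0 °C; AcOH, −20 °C
Reagents that add atoms: none
Why: Payne rearrangement under aprotic conditions: the C1 alkoxide attacks C10 in a 3-exo-tet displacement anti to the C10–O bond, so C1 keeps and C10 inverts its configuration, and the primary C14 alkoxide is released and carries the chain by proton exchange. The trisubstituted oxirane and the primary alkoxide lie on the favoured side of the equilibrium, and substoichiometric base, low temperature and an early acidic quench limit acyl transfer and deprotonation of the butenolide.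

## Compound list

1 | 2-methylprop-2-en-1-ol | CC(=C)CO | starting material
2 | 1-methoxy-4-{[(2-methylprop-2-en-1-yl)oxy]methyl}benzene | CC(=C)COCc1ccc(OC)cc1 | intermediate
3 | ethyl glyoxylate | CCOC(=O)C=O | starting material
4 | ethyl (2S)-2-hydroxy-4-{[(4-methoxybenzyl)oxy]methyl}pent-4-enoate | CCOC(=O)[C@@H](O)CC(=C)COCc1ccc(OC)cc1 | intermediate
5 | ethyl (2S)-4-{[(4-methoxybenzyl)oxy]methyl}-2-[(triethylsilyl)oxy]pent-4-enoate | CCOC(=O)[C@@H](O[Si](CC)(CC)CC)CC(=C)COCc1ccc(OC)cc1 | intermediate
6 | methyl 3-hydroxypropanoate | COC(=O)CCO | starting material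
7 | methyl 3-{[tert-butyl(dimethyl)silyl]oxy}propanoate | COC(=O)CCO[Si](C)(C)C(C)(C)C | intermediate
8 | methyl (4S)-2-({[tert-butyl(dimethyl)silyl]oxy}methyl)-6-{[(4-methoxybenzyl)oxy]methyl}-3-oxo-4-[(triethylsilyl)oxy]hept-6-enoate (C2 epimers) | COC(=O)C(CO[Si](C)(C)C(C)(C)C)C(=O)[C@@H](O[Si](CC)(CC)CC)CC(=C)COCc1ccc(OC)cc1 | intermediate
9 | methyl (2Z,4S)-2-({[tert-butyl(dimethyl)silyl]oxy}methyl)-6-{[(4-methoxybenzyl)oxy]methyl}-4-[(triethylsilyl)oxy]-3-{[(trifluoromethyl)sulfonyl]oxy}hepta-2,6-dienoate | COC(=O)/C(CO[Si](C)(C)C(C)(C)C)=C(\OS(=O)(=O)C(F)(F)F)[C@@H](O[Si](CC)(CC)CC)CC(=C)COCc1ccc(OC)cc1 | intermediate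
10 | (2Z)-3-methylpent-2-en-4-yn-1-ol | C#C/C(C)=C\CO | starting material
11 | [(2S,3R)-3-ethynyl-3-methyloxiran-2-yl]methanol | C#C[C@@]1(C)O[C@H]1CO | intermediate
12 | (2R,3R)-3-ethynyl-3-methyloxirane-2-carbaldehyde | C#C[C@@]1(C)O[C@H]1C=O | intermediate
13 | methyl (2E,4S)-2-({[tert-butyl(dimethyl)silyl]oxy}methyl)-3-{(S)-[(2S,3R)-3-ethynyl-3-methyloxiran-2-yl](hydroxy)methyl}-6-{[(4-methoxybenzyl)oxy]methyl}-4-[(triethylsilyl)oxy]hepta-2,6-dienoate, formed as its chromium alkoxide | COC(=O)/C(CO[Si](C)(C)C(C)(C)C)=C(\[C@H](O)[C@@H]1O[C@]1(C)C#C)[C@@H](O[Si](CC)(CC)CC)CC(=C)COCc1ccc(OC)cc1 | intermediate (not isolated)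
14 | (5S)-3-({[tert-butyl(dimethyl)silyl]oxy}methyl)-5-[(2S,3R)-3-ethynyl-3-methyloxiran-2-yl]-4-[(1S)-3-{[(4-methoxybenzyl)oxy]methyl}-1-[(triethylsilyl)oxy]but-3-en-1-yl]furan-2(5H)-one | O=C1O[C@H]([C@@H]2O[C@]2(C)C#C)C([C@@H](O[Si](CC)(CC)CC)CC(=C)COCc2ccc(OC)cc2)=C1CO[Si](C)(C)C(C)(C)C | intermediate
15 | (5S)-5-[(2S,3R)-3-ethynyl-3-methyloxiran-2-yl]-4-[(1S)-1-hydroxy-3-{[(4-methoxybenzyl)oxy]methyl}but-3-en-1-yl]-3-(hydroxymethyl)furan-2(5H)-one | O=C1O[C@H]([C@@H]2O[C@]2(C)C#C)C([C@@H](O)CC(=C)COCc2ccc(OC)cc2)=C1CO | intermediate
16 | {(5S)-5-[(2S,3R)-3-ethynyl-3-methyloxiran-2-yl]-4-[(1S)-1-hydroxy-3-{[(4-methoxybenzyl)oxy]methyl}but-3-en-1-yl]-2-oxo-2,5-dihydrofuran-3-yl}methyl acetate | O=C1O[C@H]([C@@H]2O[C@]2(C)C#C)C([C@@H](O)CC(=C)COCc2ccc(OC)cc2)=C1COC(C)=O | intermediate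
17 | (2R)-2-methylbutanoic acid | CC[C@@H](C)C(=O)O | starting material
18 | (1S)-1-{(2S)-4-(acetoxymethyl)-2-[(2S,3R)-3-ethynyl-3-methyloxiran-2-yl]-5-oxo-2,5-dihydrofuran-3-yl}-3-{[(4-methoxybenzyl)oxy]methyl}but-3-en-1-yl (2R)-2-methylbutanoate | O=C1O[C@H]([C@@H]2O[C@]2(C)C#C)C([C@@H](OC(=O)[C@H](C)CC)CC(=C)COCc2ccc(OC)cc2)=C1COC(C)=O | intermediate
19 | (1S)-1-{(2S)-4-(acetoxymethyl)-2-[(2S,3R)-3-ethynyl-3-methyloxiran-2-yl]-5-oxo-2,5-dihydrofuran-3-yl}-3-(hydroxymethyl)but-3-en-1-yl (2R)-2-methylbutanoate | O=C1O[C@H]([C@@H]2O[C@]2(C)C#C)C([C@@H](OC(=O)[C@H](C)CC)CC(=C)CO)=C1COC(C)=O | intermediate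
20 | (1S)-1-{(2S)-4-(acetoxymethyl)-2-[(2S,3R)-3-ethynyl-3-methyloxiran-2-yl]-5-oxo-2,5-dihydrofuran-3-yl}-2-[(2S)-2-(hydroxymethyl)oxiran-2-yl]ethyl (2R)-2-methylbutanoate | O=C1O[C@H]([C@@H]2O[C@]2(C)C#C)C([C@@H](OC(=O)[C@H](C)CC)C[C@]2(CO)CO2)=C1COC(C)=O | intermediate
21 | (1S)-1-{(2S)-4-(acetoxymethyl)-2-[(2S,3R)-3-(iodoethynyl)-3-methyloxiran-2-yl]-5-oxo-2,5-dihydrofuran-3-yl}-2-[(2S)-2-(hydroxymethyl)oxiran-2-yl]ethyl (2R)-2-methylbutanoate | O=C1O[C@H]([C@@H]2O[C@]2(C)C#CI)C([C@@H](OC(=O)[C@H](C)CC)C[C@]2(CO)CO2)=C1COC(C)=O | intermediate
22 | (1S)-1-{(2S)-4-(acetoxymethyl)-2-{(2S,3R)-3-[(Z)-2-iodoethenyl]-3-methyloxiran-2-yl}-5-oxo-2,5-dihydrofuran-3-yl}-2-[(2S)-2-(hydroxymethyl)oxiran-2-yl]ethyl (2R)-2-methylbutanoate | O=C1O[C@H]([C@@H]2O[C@]2(C)/C=C\I)C([C@@H](OC(=O)[C@H](C)CC)C[C@]2(CO)CO2)=C1COC(C)=O | intermediate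
23 | (1S)-1-{(2S)-4-(acetoxymethyl)-2-{(2S,3R)-3-[(Z)-2-iodoethenyl]-3-methyloxiran-2-yl}-5-oxo-2,5-dihydrofuran-3-yl}-2-[(2R)-2-formyloxiran-2-yl]ethyl (2R)-2-methylbutanoate | O=C[C@]1(CO1)C[C@H](OC(=O)[C@H](C)CC)C1=C(COC(C)=O)C(=O)O[C@@H]1[C@@H]1O[C@]1(C)/C=C\I | intermediate
24 | (1R,4R,5S,6S,8S,10R)-13-acetoxy-4,5:10,14-diepoxy-1-hydroxygermacra-2(Z),7(11)-dien-6,12-olide 8-O-[(2R)-2-methylbutanoate] | CC[C@@H](C)C(=O)O[C@H]1C[C@@]2(CO2)[C@H](O)/C=C\[C@@]2(C)O[C@H]2[C@H]2OC(=O)C(COC(C)=O)=C12 | intermediate
25 | (1R,4R,5S,6S,8S,10S)-13-acetoxy-1,10:4,5-diepoxy-14-hydroxygermacra-2(Z),7(11)-dien-6,12-olide 8-O-[(2R)-2-methylbutanoate] | CC[C@@H](C)C(=O)O[C@H]1C[C@@]2(CO)O[C@@H]2/C=C\[C@@]2(C)O[C@H]2[C@H]2OC(=O)C(COC(C)=O)=C12 | target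

## Step count and least certain steps

Total: 19 steps. Longest linear sequence: 16 steps (1, 2, 4, 5, 8, 9, 14, 15, 16, 18, 19, 20, 21, 22, 23, 24, 25).

**Step 18 (key step).** The most likely failure is poor facial selectivity at C1. The two Felkin rotamers differ only in which methylene on C10 lies beside the carbonyl oxygen, and the strain of the forming ring may override the small difference; oligomerisation and reduction of the C–I bond compete at the dilution needed. Fallback: the mixture of C1 epimers that contains 24 would be oxidised (Dess–Martin periodinane, pyridine, CH2Cl2) to the macrocyclic C1 ketone F1. The carbonyl group would then be reduced under reagent control with a 2-methyl-CBS-oxazaborolidine and catecholborane at −78 °C (Corey–Bakshi–Shibata reduction, catalyst enantiomer chosen on the first run). This returns to 24 and replaces a substrate-controlled addition by a reagent-controlled reduction.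

**Step 19.** The alkoxide may be diverted in three ways:
- acyl transfer from O8 to the newly formed primary alkoxide through a seven-membered transition state;
- removal of C6–H, followed by opening of the 4,5-oxirane or loss of acetate from C13;
- transannular 5-exo attack of O1 on C4.

All three compete with a 3-exo displacement at a fully substituted carbon. Fallback: setting out from 24, silylation with 1-(trimethylsilyl)imidazole gives the C1 trimethylsilyl ether F2. A catalytic amount of the anhydrous fluoride Bu4N[Ph3SiF2] in THF at −40 °C frees a little C1 alkoxide, which rearranges, and the primary alkoxide takes the silyl group from the next molecule of F2. The rearranged C14 trimethylsilyl ether F3 therefore accumulates and no alkoxide builds up. Citric acid in methanol then removes the silyl group and the route is rejoined at 25.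

**Step 9.** Oxidative addition and transmetalation of a hindered, tetrasubstituted enol triflate may be slow, so that reduction or homocoupling takes over. Induction from C5 may also be modest, and the nickel catalyst may ionise the alkynyl oxirane. Fallback: setting out from 9, stannylation (Pd(PPh3)4, (Me3Sn)2, LiCl, THF, 60 °C) gives the alkenylstannane F4, and iodine in CH2Cl2 at 0 °C gives the (Z)-iodo ester F5. Iodine–magnesium exchange (i-PrMgCl·LiCl, THF, −40 °C) and addition of 12 at −78 °C then form the C6–C7 bond as a polar Grignard addition. Warming closes the lactone and the route is rejoined at 14.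

**Step 2.** Hydrogen transfer may lose regioselectivity (abstraction next to oxygen), or the ether oxygen may bind the titanium catalyst and erode the enantioselectivity. Fallback: setting out from 1, double deprotonation (n-BuLi, TMEDA) and quenching with Bu3SnCl gives 2-[(tributylstannyl)methyl]prop-2-en-1-ol F6, and NaH with 4-methoxybenzyl chloride gives its ether F7. Addition of this allylstannane to 3 under (S)-BINOL/Ti(OiPr)4 catalysis (Keck allylation, sense of induction to be confirmed) fixes the regiochemistry through the C–Sn bond and rejoins the route at 4.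

**Step 5.** The enolate of 7 may lose silyloxide faster than it acylates the hindered ester, or the ketone formed may be attacked a second time. Fallback: setting out from 5, reduction with (i-Bu)2AlH in CH2Cl2 at −78 °C gives the aldehyde F8. Aldol addition of the lithium enolate of 7 at −78 °C gives the β-hydroxy ester F9, and Dess–Martin oxidation rejoins the route at 8.

## Further compounds

F1 | step 18 | (4R,5S,6S,8S,10R)-13-acetoxy-4,5:10,14-diepoxy-1-oxogermacra-2(Z),7(11)-dien-6,12-olide 8-O-[(2R)-2-methylbutanoate] | CC[C@@H](C)C(=O)O[C@H]1C[C@@]2(CO2)C(=O)/C=C\[C@@]2(C)O[C@H]2[C@H]2OC(=O)C(COC(C)=O)=C12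
F2 | step 19 | 1-O-trimethylsilyl ether of 24 | CC[C@@H](C)C(=O)O[C@H]1C[C@@]2(CO2)[C@H](O[Si](C)(C)C)/C=C\[C@@]2(C)O[C@H]2[C@H]2OC(=O)C(COC(C)=O)=C12
F3 | step 19 | 14-O-trimethylsilyl ether of 25 | CC[C@@H](C)C(=O)O[C@H]1C[C@@]2(CO[Si](C)(C)C)O[C@@H]2/C=C\[C@@]2(C)O[C@H]2[C@H]2OC(=O)C(COC(C)=O)=C12
F4 | step 9 | methyl (2Z,4S)-2-({[tert-butyl(dimethyl)silyl]oxy}methyl)-6-{[(4-methoxybenzyl)oxy]methyl}-4-[(triethylsilyl)oxy]-3-(trimethylstannyl)hepta-2,6-dienoate | COC(=O)/C(CO[Si](C)(C)C(C)(C)C)=C(\[Sn](C)(C)C)[C@@H](O[Si](CC)(CC)CC)CC(=C)COCc1ccc(OC)cc1
F5 | step 9 | methyl (2Z,4S)-2-({[tert-butyl(dimethyl)silyl]oxy}methyl)-3-iodo-6-{[(4-methoxybenzyl)oxy]methyl}-4-[(triethylsilyl)oxy]hepta-2,6-dienoate | COC(=O)/C(CO[Si](C)(C)C(C)(C)C)=C(\I)[C@@H](O[Si](CC)(CC)CC)CC(=C)COCc1ccc(OC)cc1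
F6 | step 2 | 2-[(tributylstannyl)methyl]prop-2-en-1-ol | CCCC[Sn](CCCC)(CCCC)CC(=C)CO
F7 | step 2 | tributyl(2-{[(4-methoxybenzyl)oxy]methyl}prop-2-en-1-yl)stannane | CCCC[Sn](CCCC)(CCCC)CC(=C)COCc1ccc(OC)cc1
F8 | step 5 | (2S)-4-{[(4-methoxybenzyl)oxy]methyl}-2-[(triethylsilyl)oxy]pent-4-enal | O=C[C@@H](O[Si](CC)(CC)CC)CC(=C)COCc1ccc(OC)cc1
F9 | step 5 | methyl (4S)-2-({[tert-butyl(dimethyl)silyl]oxy}methyl)-3-hydroxy-6-{[(4-methoxybenzyl)oxy]methyl}-4-[(triethylsilyl)oxy]hept-6-enoate (C2 and C3 epimers) | COC(=O)C(CO[Si](C)(C)C(C)(C)C)C(O)[C@@H](O[Si](CC)(CC)CC)CC(=C)COCc1ccc(OC)cc1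
A1 | alternative 1 | ten-membered 1(10),2,4-trien-6-ol with C8 p-methoxybenzyl ether, C14 tert-butyldiphenylsilyl ether and a 3-{[tert-butyl(dimethyl)silyl]oxy}prop-1-en-2-yl group at C7 | COc1ccc(CO[C@H]2C/C(CO[Si](c3ccccc3)(c3ccccc3)C(C)(C)C)=C\C=C/C(C)=C/[C@@H](O)[C@@H]2C(=C)CO[Si](C)(C)C(C)(C)C)cc1
A2 | alternative 2 | 13-acetoxy-1,10:4,5-diepoxy-14-{[tert-butyl(dimethyl)silyl]oxy}-8-[(triethylsilyl)oxy]germacra-2(Z),7(11)-dien-6,12-olide | CC[Si](CC)(CC)O[C@H]1C[C@@]2(CO[Si](C)(C)C(C)(C)C)O[C@@H]2/C=C\[C@@]2(C)O[C@H]2[C@H]2OC(=O)C(COC(C)=O)=C12
A3 | alternative 3 | ten-membered 1(10),2-dien-6-one with C8 p-methoxybenzyl ether, C14 tert-butyldiphenylsilyl ether and 4,5-bis(triethylsilyl) ether | COc1ccc(CO[C@H]2C/C(CO[Si](c3ccccc3)(c3ccccc3)C(C)(C)C)=C\C=C/[C@@](C)(O[Si](CC)(CC)CC)[C@H](O[Si](CC)(CC)CC)C(=O)C2)cc1
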